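## Plan

- **Cuts.** The C2–C3 bond of ring C is cut and the 3-OH oxygen is written back between C2 and C3. This turns the pyranone into the seven-membered cyclic acetal 20 (a 1,3-benzodioxepin-5-one). Its two acetal C2–O bonds lead to ring-A diol 15 and ring-B acetal 19, and the ring-A C–geranyl, C–prenyl and C–acyl bonds lead back to phloroglucinol.
- **Enabling feature.** C2 is benzylic to the 2,4,6-trioxygenated ring B and bonded to the aryl oxygen O1, so it is an oxocarbenium-level carbon. C3 bears oxygen next to the C4 ketone, so it is the carbon end of an enediol. C2 can therefore pass from O3 to C3.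
- **Forward order.** Ring A is dressed by three directed ortho-metalations around one differently protected oxygen, the future O1: geranyl para to it, then prenyl and the hydroxyacetyl group ortho to it. Ring B comes from 2,4,6-trihydroxybenzaldehyde. 15 and 19 are joined as 20, ring C arises by contraction of the seven-membered ring, and the four MOM groups fall last.
- **Stereochemistry.** C3 is set in the key step by a chiral phosphate ion pair. C2 follows as trans, (2R,3R), by transition-state and thermodynamic preference. The E-geranyl bond is carried in from geranyl bromide.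

Key step: step 13

Assumption: the sense of induction of the binaphthyl phosphoric acid in step 13 cannot be derived on paper; the enantiomer of the acid that gives the (2R,3R) series is identified from the first run, and the route is written for it.

Abbreviations: geranyl = (2E)-3,7-dimethylocta-2,6-dien-1-yl; prenyl = 3-methylbut-2-en-1-yl; MOM = methoxymethyl; EE = 1-ethoxyethyl (its stereocentre is left undefined); TIPS = triisopropylsilyl.

## Route

Step 1
Reactants: 1 phloroglucinol
Product: 2 5-(triisopropylsilyloxy)benzene-1,3-diol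
Conditions: TIPSCl (1 equiv), imidazole, DMF, 0 °C → rt; 1 in threefold excess, removed by water wash
Reagents that add atoms: chlorotriisopropylsilane, CC(C)[Si](Cl)(C(C)C)C(C)C
Why: Silyl ether formation run as a statistical mono-protection marks one oxygen, the future O1, and the bulky, non-coordinating TIPS-oxy group later keeps lithiation away from its two ortho positions.

Step 2
Reactants: 2 5-(triisopropylsilyloxy)benzene-1,3-diol
Product: 3 [3,5-bis(methoxymethoxy)phenoxy]triisopropylsilane
Conditions: MOMCl, i-Pr2NEt, CH2Cl2, 0 °C → rt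
Reagents that add atoms: chloromethyl methyl ether, COCCl
Why: MOM ether formation on both remaining phenols installs the two cooperating directing groups for step 3, which also protect the later 5- and 7-hydroxyls.

Step 3
Reactants: 3 [3,5-bis(methoxymethoxy)phenoxy]triisopropylsilane; 4 geranyl bromide
Product: 6 [4-geranyl-3,5-bis(methoxymethoxy)phenoxy]triisopropylsilane, via aryllithium 5 (not isolated)
Conditions: n-BuLi, THF, 0 °C; then CuBr·SMe2 (10 mol%), 4, −78 °C → rt
Reagents that add atoms: none
Why: Directed ortho-metalation takes the only C–H flanked by two chelating MOM-oxy groups, and copper-catalysed SN2 allylation at the primary carbon of 4 places the geranyl chain para to the TIPS-oxy group without touching its E double bond.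

Step 4
Reactants: 6 [4-geranyl-3,5-bis(methoxymethoxy)phenoxy]triisopropylsilane
Product: 7 4-geranyl-3,5-bis(methoxymethoxy)phenol
Conditions: TBAF, THF, 0 °C; aqueous work-up
Reagents that add atoms: none
Why: Fluoride cleaves the aryl silyl ether and leaves MOM ethers and alkenes untouched, freeing the one phenol that is to become O1.

Step 5
Reactants: 7 4-geranyl-3,5-bis(methoxymethoxy)phenol
Product: 8 5-(1-ethoxyethoxy)-2-geranyl-1,3-bis(methoxymethoxy)benzene
Conditions: ethyl vinyl ether, PPTS (cat.), CH2Cl2, rt
Reagents that add atoms: ethyl vinyl ether, C=COCC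
Why: Acid-catalysed addition of the phenol to the enol ether gives an acetal-type ether that directs ortho-lithiation like MOM but can later be removed by mild acid in the presence of the aryl MOM ethers.

Step 6
Reactants: 8 5-(1-ethoxyethoxy)-2-geranyl-1,3-bis(methoxymethoxy)benzene; 9 prenyl bromide
Product: 11 1-(1-ethoxyethoxy)-4-geranyl-3,5-bis(methoxymethoxy)-2-prenylbenzene, via aryllithium 10 (not isolated)
Conditions: n-BuLi (slight deficit), TMEDA, THF, 0 °C; then CuBr·SMe2 (10 mol%), 9, −78 °C → rt
Reagents that add atoms: none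
Why: The two remaining ring C–H positions are equivalent and each lies between the EE-oxy and a MOM-oxy group, so directed ortho-metalation followed by copper-catalysed SN2 allylation can give only one mono-prenyl product.

Step 7
Reactants: 11 1-(1-ethoxyethoxy)-4-geranyl-3,5-bis(methoxymethoxy)-2-prenylbenzene; 12 2-[(tert-butyldimethylsilyl)oxy]-N-methoxy-N-methylacetamide
Product: 14 2-[(tert-butyldimethylsilyl)oxy]-1-[2-(1-ethoxyethoxy)-5-geranyl-4,6-bis(methoxymethoxy)-3-prenylphenyl]ethan-1-one, via aryllithium 13 (not isolated)
Conditions: n-BuLi, TMEDA, THF, 0 °C; then 12, −78 → 0 °C; aqueous work-up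
Reagents that add atoms: none
Why: Directed ortho-metalation at the last ring C–H and Weinreb ketone synthesis, in which the chelated tetrahedral adduct prevents over-addition, install the protected hydroxyacetyl group next to the oxygen that carries prenyl on its other side.

Step 8
Reactants: 14 2-[(tert-butyldimethylsilyl)oxy]-1-[2-(1-ethoxyethoxy)-5-geranyl-4,6-bis(methoxymethoxy)-3-prenylphenyl]ethan-1-one
Product: 15 2-hydroxy-1-[5-geranyl-2-hydroxy-4,6-bis(methoxymethoxy)-3-prenylphenyl]ethan-1-one
Conditions: camphorsulfonic acid (cat.), MeOH, 0 °C → rt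
Reagents that add atoms: none
Why: Acid-catalysed methanolysis removes the aryl 1-ethoxyethyl acetal and the primary silyl ether, both far more labile than aryl MOM ethers, and so frees exactly the phenol (future O1) and the primary alcohol (future 3-OH) needed for the acetal.

Step 9
Reactants: 16 2,4,6-trihydroxybenzaldehyde
Product: 17 2,6-dihydroxy-4-methoxybenzaldehyde
Conditions: Me2SO4 (1 equiv), K2CO3 (1 equiv), acetone, rt
Reagents that add atoms: dimethyl sulfate, COS(=O)(=O)OC
Why: O-Methylation with a hard electrophile and one equivalent of weak base takes the para hydroxyl, which is the most acidic and the only one not hydrogen-bonded to the aldehyde.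

Step 10
Reactants: 17 2,6-dihydroxy-4-methoxybenzaldehyde
Product: 18 4-methoxy-2,6-bis(methoxymethoxy)benzaldehyde
Conditions: NaH, MOMCl, DMF, 0 °C → rt
Reagents that add atoms: chloromethyl methyl ether, COCCl
Why: Williamson-type alkylation of the two chelated phenols as their sodium salts gives the bis-MOM ether, whose oxygens will stabilise positive charge at the benzylic carbon in step 13.

Step 11
Reactants: 18 4-methoxy-2,6-bis(methoxymethoxy)benzaldehyde
Product: 19 2-(dimethoxymethyl)-5-methoxy-1,3-bis(methoxymethoxy)benzene
Conditions: HC(OMe)3, PPTS (cat.), MeOH, rt; Et3N quench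
Reagents that add atoms: trimethyl orthoformate, COC(OC)OC
Why: Acid-catalysed acetalisation driven by the orthoformate converts the hindered, electron-rich aldehyde into its dimethyl acetal, the form that exchanges under very weak acid in step 12.

Step 12
Reactants: 15 2-hydroxy-1-[5-geranyl-2-hydroxy-4,6-bis(methoxymethoxy)-3-prenylphenyl]ethan-1-one; 19 2-(dimethoxymethyl)-5-methoxy-1,3-bis(methoxymethoxy)benzene
Product: 20 rac-7-geranyl-2-[4-methoxy-2,6-bis(methoxymethoxy)phenyl]-6,8-bis(methoxymethoxy)-9-prenyl-4H-1,3-benzodioxepin-5-one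
Conditions: PPTS (5 mol%), 5 Å molecular sieves, toluene, rt, reduced pressure; Et3N quench; Et3N-deactivated silica
Reagents that add atoms: none
Why: Transacetalisation in which the primary alcohol of 15 exchanges first and the neighbouring phenol, the only free one, then closes the seven-membered 1,3-dioxepinone ring while methanol is removed; the pyridinium acid should be too weak to enolise the ketone, and the new acetal centre is racemic, which does not matter because step 13 erases it.

Step 13
Reactants: 20 rac-7-geranyl-2-[4-methoxy-2,6-bis(methoxymethoxy)phenyl]-6,8-bis(methoxymethoxy)-9-prenyl-4H-1,3-benzodioxepin-5-one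
Product: 22 (2R,3R)-6-geranyl-3-hydroxy-2-[4-methoxy-2,6-bis(methoxymethoxy)phenyl]-5,7-bis(methoxymethoxy)-8-prenylchroman-4-one, via oxocarbenium–enediol ion pair 21 (not isolated)
Conditions: the appropriate enantiomer of 3,3′-bis(2,4,6-triisopropylphenyl)-1,1′-binaphthyl-2,2′-diyl hydrogen phosphate, TRIP (10 mol%), 5 Å molecular sieves, toluene (0.01 M), 0 °C → rt
Reagents that add atoms: none
Why: Proposed new method: the chiral phosphoric acid protonates the alkyl acetal oxygen O3 of 20 and the C2–O3 bond ionises, because C2 is benzylic to the 2,6-bis(methoxymethoxy)-4-methoxyphenyl ring and carries the aryl oxygen O1; this gives the oxocarbenium ion O1=C2 paired with the chiral phosphate, which hydrogen-bonds the released hydroxyacetyl arm and shuttles H-3 to form the enediol of ion pair 21. The enediol carbon C3 then adds to C2 (a formal 1,2-shift of C2 from O3 to C3), which closes ring C in a 6-(enolendo)-endo-trig mode, turns O3 into the exocyclic 3-hydroxyl and so contracts the seven-membered dioxepinone to the six-membered pyranone. The closest known reaction type is the Petasis–Ferrier rearrangement of cyclic enol acetals, in particular its chiral-phosphoric-acid-catalysed ring contraction of seven-membered cyclic vinyl acetals, together with the 1,2-Wittig shift of acetal carbons; new here is that the enol is formed by tautomerisation of a ketone and bonds through the carbon α to the departing oxygen. C3 is set by the phosphate, which shields one face of the planar enediol inside the contact ion pair; C2 follows as trans because ring B takes the pseudo-equatorial place in the half-chair transition state and because the benzylic C2–O1 bond can re-ionise under the acid and settle in the diequatorial (2R,3R) arrangement, while the racemic acetal centre is erased on ionisation, so the step is stereoconvergent. The step needs C–C instead of C–O recombination and attack through C3 instead of C4: O-recombination only regenerates acetals that re-ionise, C3 is the unhindered terminus whose attack gives the six-membered aryl ketone, and all other phenols are capped as MOM ethers so that only O1 can flank the cation.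

Step 14
Reactants: 22 (2R,3R)-6-geranyl-3-hydroxy-2-[4-methoxy-2,6-bis(methoxymethoxy)phenyl]-5,7-bis(methoxymethoxy)-8-prenylchroman-4-one
Product: 23 (2R,3R)-2-(2,6-dihydroxy-4-methoxyphenyl)-6-geranyl-3,5,7-trihydroxy-8-prenylchroman-4-one (target)
Conditions: HCl (1 M in MeOH), argon, 0 °C → rt
Reagents that add atoms: none
Why: Acid-catalysed transacetalisation of the four aryl MOM ethers to dimethoxymethane under conditions mild enough to leave the prenyl and geranyl double bonds alone; C3 is not touched and C2, if it ionises, recloses to the more stable trans isomer.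

## Compound list

1 | phloroglucinol (benzene-1,3,5-triol) | Oc1cc(O)cc(O)c1 | starting material
2 | 5-(triisopropylsilyloxy)benzene-1,3-diol | CC(C)[Si](Oc1cc(O)cc(O)c1)(C(C)C)C(C)C | intermediate
3 | [3,5-bis(methoxymethoxy)phenoxy]triisopropylsilane | COCOc1cc(OCOC)cc(O[Si](C(C)C)(C(C)C)C(C)C)c1 | intermediate
4 | geranyl bromide, (2E)-1-bromo-3,7-dimethylocta-2,6-diene | BrC/C=C(\C)CCC=C(C)C | starting material
5 | 2,6-bis(methoxymethoxy)-4-(triisopropylsilyloxy)phenyllithium | [Li]c1c(OCOC)cc(O[Si](C(C)C)(C(C)C)C(C)C)cc1OCOC | intermediate (not isolated)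
6 | [4-geranyl-3,5-bis(methoxymethoxy)phenoxy]triisopropylsilane | COCOc1cc(O[Si](C(C)C)(C(C)C)C(C)C)cc(OCOC)c1C/C=C(\C)CCC=C(C)C | intermediate
7 | 4-geranyl-3,5-bis(methoxymethoxy)phenol | COCOc1cc(O)cc(OCOC)c1C/C=C(\C)CCC=C(C)C | intermediate
8 | 5-(1-ethoxyethoxy)-2-geranyl-1,3-bis(methoxymethoxy)benzene | CCOC(C)Oc1cc(OCOC)c(C/C=C(\C)CCC=C(C)C)c(OCOC)c1 | intermediate
9 | prenyl bromide, 1-bromo-3-methylbut-2-ene | BrCC=C(C)C | starting material
10 | 2-(1-ethoxyethoxy)-5-geranyl-4,6-bis(methoxymethoxy)phenyllithium | CCOC(C)Oc1cc(OCOC)c(C/C=C(\C)CCC=C(C)C)c(OCOC)c1[Li] | intermediate (not isolated)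
11 | 1-(1-ethoxyethoxy)-4-geranyl-3,5-bis(methoxymethoxy)-2-prenylbenzene | CCOC(C)Oc1cc(OCOC)c(C/C=C(\C)CCC=C(C)C)c(OCOC)c1CC=C(C)C | intermediate
12 | 2-[(tert-butyldimethylsilyl)oxy]-N-methoxy-N-methylacetamide | CON(C)C(=O)CO[Si](C)(C)C(C)(C)C | starting material
13 | 2-(1-ethoxyethoxy)-5-geranyl-4,6-bis(methoxymethoxy)-3-prenylphenyllithium | CCOC(C)Oc1c([Li])c(OCOC)c(C/C=C(\C)CCC=C(C)C)c(OCOC)c1CC=C(C)C | intermediate (not isolated)
14 | 2-[(tert-butyldimethylsilyl)oxy]-1-[2-(1-ethoxyethoxy)-5-geranyl-4,6-bis(methoxymethoxy)-3-prenylphenyl]ethan-1-one | CCOC(C)Oc1c(C(=O)CO[Si](C)(C)C(C)(C)C)c(OCOC)c(C/C=C(\C)CCC=C(C)C)c(OCOC)c1CC=C(C)C | intermediate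
15 | 2-hydroxy-1-[5-geranyl-2-hydroxy-4,6-bis(methoxymethoxy)-3-prenylphenyl]ethan-1-one | OCC(=O)c1c(O)c(CC=C(C)C)c(OCOC)c(C/C=C(\C)CCC=C(C)C)c1OCOC | intermediate
16 | 2,4,6-trihydroxybenzaldehyde | O=Cc1c(O)cc(O)cc1O | starting material
17 | 2,6-dihydroxy-4-methoxybenzaldehyde | COc1cc(O)c(C=O)c(O)c1 | intermediate
18 | 4-methoxy-2,6-bis(methoxymethoxy)benzaldehyde | COCOc1cc(OC)cc(OCOC)c1C=O | intermediate
19 | 2-(dimethoxymethyl)-5-methoxy-1,3-bis(methoxymethoxy)benzene | COCOc1cc(OC)cc(OCOC)c1C(OC)OC | intermediate
20 | rac-7-geranyl-2-[4-methoxy-2,6-bis(methoxymethoxy)phenyl]-6,8-bis(methoxymethoxy)-9-prenyl-4H-1,3-benzodioxepin-5-one | COCOc1cc(OC)cc(OCOC)c1C1OCC(=O)c2c(OCOC)c(C/C=C(\C)CCC=C(C)C)c(OCOC)c(CC=C(C)C)c2O1 | intermediate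
21 | ring-opened oxocarbenium–enediol (cation shown; counter-ion is the phosphate of the catalyst) | COCOc1cc(OC)cc(OCOC)c1C=[O+]c1c(CC=C(C)C)c(OCOC)c(C/C=C(\C)CCC=C(C)C)c(OCOC)c1C(O)=CO | intermediate (not isolated)
22 | (2R,3R)-6-geranyl-3-hydroxy-2-[4-methoxy-2,6-bis(methoxymethoxy)phenyl]-5,7-bis(methoxymethoxy)-8-prenylchroman-4-one | COc1cc(OCOC)c([C@H]2Oc3c(CC=C(C)C)c(OCOC)c(C/C=C(\C)CCC=C(C)C)c(OCOC)c3C(=O)[C@@H]2O)c(OCOC)c1 | intermediate
23 | (2R,3R)-2-(2,6-dihydroxy-4-methoxyphenyl)-6-geranyl-3,5,7-trihydroxy-8-prenylchroman-4-one | COc1cc(O)c([C@H]2Oc3c(CC=C(C)C)c(O)c(C/C=C(\C)CCC=C(C)C)c(O)c3C(=O)[C@@H]2O)c(O)c1 | target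

## Step count and risks

Total steps: 14. Longest linear sequence: 11 (steps 1–8, 12, 13, 14).

**Step 13 (bears the label).**
- What may go wrong: enolisation of the hindered aryl ketone may be slower than capture of the oxocarbenium carbon by the neighbouring prenyl double bond (Prins-type closure) or by ring B of a second molecule.
- Facial selectivity at C3 may be low, and the product may lose configuration at C3 by its own enolisation under the acid.
- Fallback (known chemistry, from 11 and 18, rejoining at 22): 11 is lithiated as in step 7 and quenched with N-methoxy-N-methylacetamide to give the methyl ketone 1-[2-(1-ethoxyethoxy)-5-geranyl-4,6-bis(methoxymethoxy)-3-prenylphenyl]ethan-1-one F1. Claisen–Schmidt condensation with aldehyde 18 (KOH, EtOH/THF) gives the (E)-chalcone F2. Juliá–Colonna epoxidation (poly-L-leucine, urea·H2O2, DBU, THF) gives the (αR,βS)-epoxy ketone F3. PPTS in MeOH then removes the ethoxyethyl group, and the freed phenol, the only one next to the ketone, opens the epoxide at the benzylic carbon with inversion to give 22.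

**Step 12.**
- What may go wrong: ring closure by the hindered, hydrogen-bonded phenol may stall at the open mixed methyl acetal, or the very labile acetal may ionise further under the acid and contract prematurely without stereocontrol.
- Fallback (from 15, rejoining at 20): 15 is silylated (TMSCl, Et3N, CH2Cl2) to the bis(trimethylsilyl) ether F4. F4 is condensed with the free aldehyde 18 by silyl-transfer acetalisation (TMSOTf cat., CH2Cl2, −78 °C, pyridine quench), a kinetic acetal formation at a temperature where no rearrangement is expected.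

**Step 14.**
- What may go wrong: under protic acid the freed phenols may add to the prenyl and geranyl double bonds (chroman formation), and the C2–O1 bond, benzylic to a trioxygenated ring, may open and be intercepted by methanol.
- Fallback (from 22, rejoining at 23): TMSOTf and 2,2′-bipyridyl in CH2Cl2 at 0 °C exchange the aryl MOM ethers for silyl ethers under buffered, non-protic conditions and silylate the 3-hydroxyl, giving the pentakis(trimethylsilyl) ether F5. F5 is hydrolysed to 23 on work-up with aqueous citric acid.

## Further compounds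

F1 | step 13 | 1-[2-(1-ethoxyethoxy)-5-geranyl-4,6-bis(methoxymethoxy)-3-prenylphenyl]ethan-1-one | CCOC(C)Oc1c(C(C)=O)c(OCOC)c(C/C=C(\C)CCC=C(C)C)c(OCOC)c1CC=C(C)C
F2 | step 13 | (E)-1-[2-(1-ethoxyethoxy)-5-geranyl-4,6-bis(methoxymethoxy)-3-prenylphenyl]-3-[4-methoxy-2,6-bis(methoxymethoxy)phenyl]prop-2-en-1-one | CCOC(C)Oc1c(C(=O)/C=C/c2c(OCOC)cc(OC)cc2OCOC)c(OCOC)c(C/C=C(\C)CCC=C(C)C)c(OCOC)c1CC=C(C)C
F3 | step 13 | (αR,βS)-trans-epoxide of F2 | CCOC(C)Oc1c(C(=O)[C@@H]2O[C@H]2c3c(OCOC)cc(OC)cc3OCOC)c(OCOC)c(C/C=C(\C)CCC=C(C)C)c(OCOC)c1CC=C(C)C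
F4 | step 12 | bis(trimethylsilyl) ether of 15 | C[Si](C)(C)OCC(=O)c1c(O[Si](C)(C)C)c(CC=C(C)C)c(OCOC)c(C/C=C(\C)CCC=C(C)C)c1OCOC
F5 | step 14 | pentakis(trimethylsilyl) ether of 23 | COc1cc(O[Si](C)(C)C)c([C@H]2Oc3c(CC=C(C)C)c(O[Si](C)(C)C)c(C/C=C(\C)CCC=C(C)C)c(O[Si](C)(C)C)c3C(=O)[C@@H]2O[Si](C)(C)C)c(O[Si](C)(C)C)c1
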